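**Retrosynthetic overview**
- Last bond made: the aryl ether O–CH2 bond between O-4 of the fully C-acylated phloroglucinol and C-1 of geraniol, by a site-selective dehydrative O-geranylation (key C–O step).
- The diacyl triol comes from two successive Friedel–Crafts C-acylations of 2-methylphloroglucinol: (R)-2-methylbutanoyl first, acetyl second at the last free ring C–H.
- The only stereocentre is bought with (R)-2-methylbutanoic acid; the E-alkene is bought with geraniol.
- No ring is formed; the benzene ring is bought.

Assumption: 2-methylphloroglucinol, (R)-2-methylbutanoic acid and geraniol are bought as catalogue items; the target is the (R)-ketone with an (E)-geranyl ether, as the SMILES reads.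

**Step 1**
Reactants: 1 2-methylphloroglucinol (2-methylbenzene-1,3,5-triol); 2 (R)-2-methylbutanoic acid
Product: 4 (2R)-1-(2,4,6-trihydroxy-3-methylphenyl)-2-methylbutan-1-one, via (R)-2-methylbutanoyl chloride 3 (not isolated)
Conditions: 2 (1.05 equiv), (COCl)2 (1.0 equiv), DMF (1 mol %), CH2Cl2, 0 °C to rt, 2 h; then added to 1 (1.2 equiv), AlCl3 (3.5 equiv), PhNO2/CH2Cl2, 0 °C to rt, 6 h; 1 M HCl
Reagents that add atoms: none
Why: Friedel–Crafts acylation of a very electron-rich triol whose two free ring positions are equivalent, so only one monoketone can form; with the acid chloride limiting, the deactivated monoketone does not compete for it, and the stereocentre is carried in from 2 and kept by working at or below rt.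

**Step 2**
Reactants: 4 (2R)-1-(2,4,6-trihydroxy-3-methylphenyl)-2-methylbutan-1-one
Product: 5 (2R)-1-(3-acetyl-2,4,6-trihydroxy-5-methylphenyl)-2-methylbutan-1-one
Conditions: AcCl (1.3 equiv), AlCl3 (4 equiv), PhNO2/CH2Cl2, rt to 35 °C, 16 h; 1 M HCl
Reagents that add atoms: acetyl chloride, CC(=O)Cl
Why: Second Friedel–Crafts acylation at the only remaining ring C–H, still activated by two ortho OH and one para OH; the sec-butyl ketone sits in an aluminium chelate with its ortho phenoxide and should not enolise at 35 °C or below, so the stereocentre is kept.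

**Step 3**
Reactants: 5 (2R)-1-(3-acetyl-2,4,6-trihydroxy-5-methylphenyl)-2-methylbutan-1-one; 6 geraniol ((2E)-3,7-dimethylocta-2,6-dien-1-ol)
Product: 8 (2R)-1-[3-acetyl-4-{[(2E)-3,7-dimethylocta-2,6-dien-1-yl]oxy}-2,6-dihydroxy-5-methylphenyl]-2-methylbutan-1-one (the target), via geranyloxyphosphonium phenolate ion pair 7 (not isolated)
Conditions: 6 (1.05 equiv), PPh3 (1.15 equiv), DIAD (1.15 equiv, added over 2 h), toluene/THF 9:1 (0.05 M), −30 °C to 0 °C
Reagents that add atoms: none
Why: Proposed new method: an acyl-size-gated, site-selective Mitsunobu etherification of a phenol triad in which every OH is flanked by a carbonyl group; the PPh3/DIAD betaine takes one proton from 5 and turns 6 into the oxyphosphonium cation, and in the tight, metal-free ion pair 7 an oxygen can attack the allylic CH2 (SN2, no new stereocentre, E-alkene untouched) only when its neighbouring C=O has turned away to hydrogen-bond the other flanking OH, which swings that acyl group's alkyl residue next to the reacting oxygen; O-4 then sits between the ring CH3 and the acetyl CH3, O-6 next to the sec-butyl group and O-2 between both acyl alkyl groups, so the least hindered O-4 is alkylated, and the product, with both remaining OH locked in six-membered hydrogen bonds, does not react again; the closest known reaction type is the Mitsunobu O-alkylation of 2,4,6-trihydroxyacylphenones, which picks the one OH that is not ortho to the carbonyl, whereas discrimination between carbonyl-flanked OH groups by the size of the neighbouring acyl group has not been shown.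

**Compound list**
1 | 2-methylphloroglucinol (2-methylbenzene-1,3,5-triol) | Cc1c(O)cc(O)cc1O | starting material
2 | (R)-2-methylbutanoic acid | CC[C@@H](C)C(=O)O | starting material
3 | (R)-2-methylbutanoyl chloride | CC[C@@H](C)C(=O)Cl | intermediate
4 | (2R)-1-(2,4,6-trihydroxy-3-methylphenyl)-2-methylbutan-1-one | CC[C@@H](C)C(=O)c1c(O)c(C)c(O)cc1O | intermediate
5 | (2R)-1-(3-acetyl-2,4,6-trihydroxy-5-methylphenyl)-2-methylbutan-1-one | CC[C@@H](C)C(=O)c1c(O)c(C)c(O)c(C(C)=O)c1O | intermediate
6 | geraniol ((2E)-3,7-dimethylocta-2,6-dien-1-ol) | CC(C)=CCC/C(C)=C/CO | starting material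
7 | ion pair of [(2E)-3,7-dimethylocta-2,6-dien-1-yl]oxy(triphenyl)phosphonium and the mono-phenolate of 5 (charge drawn on O-4) | CC(C)=CCC/C(C)=C/CO[P+](c1ccccc1)(c1ccccc1)c1ccccc1.CC[C@@H](C)C(=O)c1c(O)c(C)c([O-])c(C(C)=O)c1O | intermediate
8 | (2R)-1-[3-acetyl-4-{[(2E)-3,7-dimethylocta-2,6-dien-1-yl]oxy}-2,6-dihydroxy-5-methylphenyl]-2-methylbutan-1-one | CC[C@@H](C)C(=O)c1c(O)c(C)c(OC/C=C(\C)CCC=C(C)C)c(C(C)=O)c1O | target

**Step count**
Total steps: 3. Longest linear sequence: 3 (1 or 2 → 4 → 5 → 8).

**Steps most likely to fail**

Step 3 (the proposed new step). The risk is that the O-6 or O-2 ether forms alongside, or that the ring is C-alkylated. The fallback uses known chemistry only, sets out from 4 and comes back at 8.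
- Iodination of the one free ring position of 4 (NIS, MeCN, 0 °C) gives (2R)-1-(2,4,6-trihydroxy-3-iodo-5-methylphenyl)-2-methylbutan-1-one F1.
- Geranyl bromide and K2CO3 in acetone at rt alkylate the only OH that is not ortho to the ketone (the known para selectivity of 2,4,6-trihydroxyacylphenones). This gives (2R)-1-[4-{[(2E)-3,7-dimethylocta-2,6-dien-1-yl]oxy}-2,6-dihydroxy-3-iodo-5-methylphenyl]-2-methylbutan-1-one F2.
- Stille coupling with tributyl(1-ethoxyvinyl)stannane (PdCl2(PPh3)2, toluene, 80 °C) gives (2R)-1-[4-{[(2E)-3,7-dimethylocta-2,6-dien-1-yl]oxy}-3-(1-ethoxyethenyl)-2,6-dihydroxy-5-methylphenyl]-2-methylbutan-1-one F3.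
- 1 M HCl in THF at 0 °C hydrolyses the enol ether to the acetyl group of 8.

Here the ether oxygen is fixed before the second carbonyl exists, so no site choice arises.

Step 2. The risk is partial loss of ee at the ketone α-carbon during the long AlCl3 contact, or incomplete acylation of the deactivated ring. The fallback reverses the order of the two acylations, sets out from 1 and comes back at 5. Acetylation of 1 (AcCl, AlCl3, PhNO2/CH2Cl2, 0 °C to rt) gives 1-(2,4,6-trihydroxy-3-methylphenyl)ethan-1-one F4. Its last ring C–H is then acylated with 3, made from 2 as in step 1 (AlCl3, PhNO2, 40 °C). The stereocentre then meets the Lewis acid only once.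

Step 1. The risk is partial racemisation of the acid chloride through the ketene, or some diacylation. The fallback obtains the stereocentre by resolution instead, sets out from 1 and comes back at 4. Friedel–Crafts acylation with cheap racemic 2-methylbutanoyl chloride (AlCl3, PhNO2/CH2Cl2, 0 °C to rt) gives racemic 1-(2,4,6-trihydroxy-3-methylphenyl)-2-methylbutan-1-one F5. Preparative chiral SFC on an amylose-type phase then delivers the (R)-ketone 4; partly racemised 4 from step 1 can be upgraded the same way.

**Further compounds**
F1 | step 3 | (2R)-1-(2,4,6-trihydroxy-3-iodo-5-methylphenyl)-2-methylbutan-1-one | CC[C@@H](C)C(=O)c1c(O)c(C)c(O)c(I)c1O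
F2 | step 3 | (2R)-1-[4-{[(2E)-3,7-dimethylocta-2,6-dien-1-yl]oxy}-2,6-dihydroxy-3-iodo-5-methylphenyl]-2-methylbutan-1-one | CC[C@@H](C)C(=O)c1c(O)c(C)c(OC/C=C(\C)CCC=C(C)C)c(I)c1O
F3 | step 3 | (2R)-1-[4-{[(2E)-3,7-dimethylocta-2,6-dien-1-yl]oxy}-3-(1-ethoxyethenyl)-2,6-dihydroxy-5-methylphenyl]-2-methylbutan-1-one | CC[C@@H](C)C(=O)c1c(O)c(C)c(OC/C=C(\C)CCC=C(C)C)c(C(=C)OCC)c1O
F4 | step 2 | 1-(2,4,6-trihydroxy-3-methylphenyl)ethan-1-one | CC(=O)c1c(O)cc(O)c(C)c1O
F5 | step 1 | racemic 1-(2,4,6-trihydroxy-3-methylphenyl)-2-methylbutan-1-one | CCC(C)C(=O)c1c(O)c(C)c(O)cc1O
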